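The seven-membered ring is cut at both bonds to its ring-fusion atoms, C3a–C4 and C8a–C8 (azulene numbering). The key step exploits that C3a and C8a, shared by both rings, are adjacent and that C4 and C8 are plain CH2 groups: a rhodium-catalysed (5+2) cycloaddition joins an internal alkyne (C3a, C8a) to 1-methyl-1-vinylcyclopropane (C4–C8) and delivers the cycloheptadiene with the C5=C6 methyl alkene, the precursor of the 5-acetoxy-6-methylidene unit. The alkyne carries a silyl-protected dienyl carbinol, so oxidation gives a dienone whose enantioselective silicon-directed Nazarov cyclisation adds the cyclopentane and the quaternary C3a. Hydrogenation anti to the angular methyl sets the trans fusion.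

Key step: step 4

Remark on the chemistry: azulene numbering is used for the core (C1 side-chain carbon, C3a methyl-bearing quaternary carbon, C5 acetoxy carbon, C6 methylidene carbon, C8a ring-fusion CH). The carbinol centre of 5–8 is racemic by design because step 5 removes it. The CIP descriptor at C3a changes from S (10–15) to R (16–20) without any change in spatial arrangement.

Step 1
Reactants: 1 1-methylcyclopropane-1-carbaldehyde
Product: 2 1-ethenyl-1-methylcyclopropane
Conditions: Ph3PCH3Br, KOtBu, tetraglyme, 0 °C to rt; product distilled from the pot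
Reagents that add atoms: methyltriphenylphosphonium bromide, C[P+](c1ccccc1)(c1ccccc1)c1ccccc1.[Br-]
Why: Wittig methylenation of a non-enolisable aldehyde should give the volatile 1-substituted vinylcyclopropane, and no stereocentre is formed.

Step 2
Reactants: 3 (2E)-3-(trimethylsilyl)prop-2-en-1-ol
Product: 4 (2E)-3-(trimethylsilyl)prop-2-enal
Conditions: MnO2, CH2Cl2, rt
Reagents that add atoms: none
Why: MnO2 oxidation is selective for the allylic alcohol and should leave the alkenylsilane and its E geometry untouched.

Step 3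
Reactants: 4 (2E)-3-(trimethylsilyl)prop-2-enal
Product: 6 triethyl{[(1E)-1-(trimethylsilyl)hex-1-en-4-yn-3-yl]oxy}silane (racemic), via bromomagnesium alkoxide 5 (not isolated)
Conditions: CH3C≡CMgBr, THF, −78 to 0 °C; then Et3SiCl, imidazole (cat.), 0 °C to rt
Reagents that add atoms: prop-1-yn-1-ylmagnesium bromide, CC#C[Mg]Br; chlorotriethylsilane, CC[Si](Cl)(CC)CC
Why: Alkynyl Grignard 1,2-addition to the enal and in-flask O-silylation of the alkoxide should give the propargylic silyl ether, whose carbinol centre is deliberately racemic (step 5 removes it) and whose bulky silyloxy-bearing carbon is there to steer the regiochemistry of step 4.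

Step 4
Reactants: 2 1-ethenyl-1-methylcyclopropane; 6 triethyl{[(1E)-1-(trimethylsilyl)hex-1-en-4-yn-3-yl]oxy}silane
Product: 7 {[(2E)-1-(2,5-dimethylcyclohepta-1,4-dien-1-yl)-3-(trimethylsilyl)prop-2-en-1-yl]oxy}triethylsilane (racemic)
Conditions: [Rh(CO)2Cl]2 (5 mol %), 2 (3 equiv), ClCH2CH2Cl, 80 °C, sealed tube
Reagents that add atoms: none
Why: Monovalent rhodium opens the cyclopropane of 2 next to the vinyl group to a σ-alkyl/π-allyl rhodacycle of trivalent rhodium, the alkyne of 6 inserts into the rhodium–allyl bond so that the vinyl terminus (future C4) bonds to the methyl-bearing alkyne carbon (future C3a), and C(sp3)–C(sp2) reductive elimination then joins the former cyclopropane CH2 (future C8) to the other alkyne carbon (future C8a). The closest known reaction type is the rhodium-catalysed intermolecular (5+2) cycloaddition of 1-substituted vinylcyclopropanes with alkynes, used here with an internal propargylic silyl ether. The seven-membered ring is closed by this formal cycloaddition (migratory insertion, then reductive elimination from an eight-membered rhodacycle), and both new sigma bonds end on the two alkyne carbons. No ring stereocentre is created, and the racemic carbinol centre carried by 6 is removed in step 5. The selectivity needed is regiochemical, because only the orientation with the methyl-bearing alkyne carbon next to the vinyl terminus puts the ring alkene at C5=C6 and not at C6=C7; it should be secured sterically, the bulky CH(OSiEt3)(CH=CHSiMe3) substituent taking the alkyne carbon remote from the first-formed C–C bond (the carbon bound to rhodium). The 1-methyl group of 2 favours the s-cis conformer needed for ring opening and becomes the C6 methyl.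

Step 5
Reactants: 7 {[(2E)-1-(2,5-dimethylcyclohepta-1,4-dien-1-yl)-3-(trimethylsilyl)prop-2-en-1-yl]oxy}triethylsilane
Product: 9 (2E)-1-(2,5-dimethylcyclohepta-1,4-dien-1-yl)-3-(trimethylsilyl)prop-2-en-1-one, via dienyl carbinol 8 (not isolated)
Conditions: Bu4NF, AcOH, THF, 0 °C; then MnO2, CH2Cl2, rt
Reagents that add atoms: none
Why: Buffered fluoride cleavage of the triethylsilyl ether (the alkenyl SiMe3 group should survive at 0 °C) and MnO2 oxidation of the doubly allylic alcohol should give the cross-conjugated dienone and delete the carbinol stereocentre.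

Step 6
Reactants: 9 (2E)-1-(2,5-dimethylcyclohepta-1,4-dien-1-yl)-3-(trimethylsilyl)prop-2-en-1-one
Product: 10 (3aS)-3a,6-dimethyl-4,7,8,8a-tetrahydroazulen-1(3aH)-one (C8a epimers, both usable)
Conditions: Zn(OTf)2 (10 mol %), chiral spirobiindane phosphoric acid (10 mol %, enantiomer chosen to give 3aS), PhOH (1.2 equiv), ClCH2CH2Cl, 40 °C
Reagents that add atoms: none
Why: In this enantioselective silicon-directed Nazarov cyclisation the zinc-bound dienone should undergo conrotatory 4π electrocyclisation whose sense of rotation is imposed by the chiral phosphate (catalyst control sets the quaternary C3a), the β-silicon directs loss of Me3Si to phenol so that the alkene ends at C2=C3, and C8a is protonated without control because step 7 erases it.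

Step 7
Reactants: 10 (3aS)-3a,6-dimethyl-4,7,8,8a-tetrahydroazulen-1(3aH)-one
Product: 12 (3aS)-3a,6-dimethyl-3a,4,7,8-tetrahydroazulen-1-yl trifluoromethanesulfonate, via lithium dienolate 11 (not isolated)
Conditions: LDA, THF, −78 °C; then PhNTf2, −78 to 0 °C
Reagents that add atoms: N-phenylbis(trifluoromethanesulfonimide), O=S(=O)(N(c1ccccc1)S(=O)(=O)C(F)(F)F)C(F)(F)F
Why: Kinetic deprotonation at C8a, the only enolisable position of this 3a-quaternary cyclopentenone, and O-triflation of the cross-conjugated dienolate should give the dienyl triflate regiospecifically and remove the C8a stereocentre.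

Step 8
Reactants: 12 (3aS)-3a,6-dimethyl-3a,4,7,8-tetrahydroazulen-1-yl trifluoromethanesulfonate
Product: 14 1-[(3aS)-3a,6-dimethyl-3a,4,7,8-tetrahydroazulen-1-yl]ethan-1-one, via ethoxy triene 13 (not isolated)
Conditions: Bu3SnC(OEt)=CH2, Pd(PPh3)4 (5 mol %), LiCl, THF, 65 °C; then 1 M HCl, rt
Reagents that add atoms: tributyl(1-ethoxyethenyl)stannane, C=C(OCC)[Sn](CCCC)(CCCC)CCCC; water, O
Why: Stille coupling of the alkenyl triflate with an acetyl-anion equivalent and hydrolysis of the enol ether should install the C1 acetyl group without forming a stereocentre.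

Step 9
Reactants: 14 1-[(3aS)-3a,6-dimethyl-3a,4,7,8-tetrahydroazulen-1-yl]ethan-1-one
Product: 15 1-[(3aS,5S,6R)-5,6-epoxy-3a,6-dimethyl-3a,4,5,6,7,8-hexahydroazulen-1-yl]ethan-1-one
Conditions: mCPBA, NaHCO3, CH2Cl2, 0 °C
Reagents that add atoms: 3-chloroperoxybenzoic acid, O=C(OO)c1cccc(Cl)c1
Why: Prilezhaev epoxidation should pick the only electron-rich alkene (the isolated trisubstituted C5=C6) over the acyl diene and should come from the face opposite the pseudo-axial 3a-methyl, which is 1,3 to C5 (substrate control, as in epoxidation of 2-ene steroids anti to the angular methyl), setting C5 and C6.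

Step 10
Reactants: 15 1-[(3aS,5S,6R)-5,6-epoxy-3a,6-dimethyl-3a,4,5,6,7,8-hexahydroazulen-1-yl]ethan-1-one
Product: 16 1-[(1S,3aR,5S,6R,8aS)-5,6-epoxy-3a,6-dimethyldecahydroazulen-1-yl]ethan-1-one
Conditions: H2 (4 atm), 10% Pd/C, EtOAc, rt
Reagents that add atoms: none
Why: Heterogeneous syn hydrogenation of the 1-acyl cyclopentadiene from the face opposite the angular 3a-methyl should place H-8a and H-1 on the same side, giving the trans ring fusion and the acetyl group cis to C8 (substrate control, compare hydrogenation of 14-ene steroids to the trans hydrindane), while the trisubstituted oxirane and the ketone should survive.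

Step 11
Reactants: 16 1-[(1S,3aR,5S,6R,8aS)-5,6-epoxy-3a,6-dimethyldecahydroazulen-1-yl]ethan-1-one
Product: 17 (2S)-2-[(1S,3aR,5S,6R,8aS)-5,6-epoxy-3a,6-dimethyldecahydroazulen-1-yl]pent-4-en-2-ol
Conditions: CH2=CHCH2MgBr, THF, −78 °C
Reagents that add atoms: allylmagnesium bromide, C=CC[Mg]Br
Why: Grignard 1,2-addition under 1,2-asymmetric induction by C1, with the ring-fusion carbon C8a as the large substituent anti to the nucleophile, should give the (S)-carbinol (the same sense as alkyl Grignard additions to 20-oxo steroids), and the cold, fast allyl addition should outrun enolisation and oxirane opening.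

Step 12
Reactants: 17 (2S)-2-[(1S,3aR,5S,6R,8aS)-5,6-epoxy-3a,6-dimethyldecahydroazulen-1-yl]pent-4-en-2-ol
Product: 18 (1S,3aR,5S,8aS)-1-[(2S)-2-hydroxypent-4-en-2-yl]-3a-methyl-6-methylidenedecahydroazulen-5-ol
Conditions: Et2NLi (from Et2NH, n-BuLi; 5 equiv), Et2O, 0 °C to reflux
Reagents that add atoms: none
Why: In this base-induced epoxide to allylic alcohol rearrangement (syn β-elimination) the amide should remove a primary hydrogen of the C6 methyl group, so the exocyclic methylidene forms and C5 keeps its configuration because the C5–O bond is not touched.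

Step 13
Reactants: 18 (1S,3aR,5S,8aS)-1-[(2S)-2-hydroxypent-4-en-2-yl]-3a-methyl-6-methylidenedecahydroazulen-5-ol
Product: 19 (1S,3aR,5S,8aS)-1-[(2S)-2-hydroxypent-4-en-2-yl]-3a-methyl-6-methylidenedecahydroazulen-5-yl acetate
Conditions: Ac2O, pyridine, DMAP (cat.), CH2Cl2, 0 °C
Reagents that add atoms: acetic anhydride, CC(=O)OC(C)=O
Why: Acylation under nucleophilic catalysis should be selective for the secondary allylic alcohol, the tertiary alcohol staying free.

Step 14
Reactants: 19 (1S,3aR,5S,8aS)-1-[(2S)-2-hydroxypent-4-en-2-yl]-3a-methyl-6-methylidenedecahydroazulen-5-yl acetate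
Product: 20 (1S,3aR,5S,8aS)-1-[(2S,4E)-2,6-dihydroxy-6-methylhept-4-en-2-yl]-3a-methyl-6-methylidenedecahydroazulen-5-yl acetate
Conditions: 2-methylbut-3-en-2-ol (8 equiv), second-generation Grubbs catalyst (5 mol %), CH2Cl2, 40 °C
Reagents that add atoms: 2-methylbut-3-en-2-ol, C=CC(C)(C)O
Why: Olefin cross-metathesis of the monosubstituted allyl alkene with excess tertiary allylic alcohol should give the E alkene under thermodynamic control, the hindered 1,1-disubstituted methylidene not taking part.

Compound list
1 | 1-methylcyclopropane-1-carbaldehyde | CC1(C=O)CC1 | starting material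
2 | 1-ethenyl-1-methylcyclopropane | C=CC1(C)CC1 | intermediate
3 | (2E)-3-(trimethylsilyl)prop-2-en-1-ol | C[Si](C)(C)/C=C/CO | starting material
4 | (2E)-3-(trimethylsilyl)prop-2-enal | C[Si](C)(C)/C=C/C=O | intermediate
5 | bromomagnesium (1E)-1-(trimethylsilyl)hex-1-en-4-yn-3-olate, racemic | CC#CC(O[Mg]Br)/C=C/[Si](C)(C)C | intermediate
6 | triethyl{[(1E)-1-(trimethylsilyl)hex-1-en-4-yn-3-yl]oxy}silane, racemic | CC#CC(O[Si](CC)(CC)CC)/C=C/[Si](C)(C)C | intermediate
7 | {[(2E)-1-(2,5-dimethylcyclohepta-1,4-dien-1-yl)-3-(trimethylsilyl)prop-2-en-1-yl]oxy}triethylsilane, racemic | CC1=CCC(C)=C(CC1)C(O[Si](CC)(CC)CC)/C=C/[Si](C)(C)C | intermediate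
8 | (2E)-1-(2,5-dimethylcyclohepta-1,4-dien-1-yl)-3-(trimethylsilyl)prop-2-en-1-ol, racemic | CC1=CCC(C)=C(CC1)C(O)/C=C/[Si](C)(C)C | intermediate
9 | (2E)-1-(2,5-dimethylcyclohepta-1,4-dien-1-yl)-3-(trimethylsilyl)prop-2-en-1-one | CC1=CCC(C)=C(CC1)C(=O)/C=C/[Si](C)(C)C | intermediate
10 | (3aS)-3a,6-dimethyl-4,7,8,8a-tetrahydroazulen-1(3aH)-one, C8a left undefined on purpose | CC1=CC[C@@]2(C)C=CC(=O)C2CC1 | intermediate
11 | lithium (3aS)-3a,6-dimethyl-3a,4,7,8-tetrahydroazulen-1-olate | CC1=CC[C@@]2(C)C=CC(O[Li])=C2CC1 | intermediate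
12 | (3aS)-3a,6-dimethyl-3a,4,7,8-tetrahydroazulen-1-yl trifluoromethanesulfonate | CC1=CC[C@@]2(C)C=CC(OS(=O)(=O)C(F)(F)F)=C2CC1 | intermediate
13 | (3aS)-1-(1-ethoxyethenyl)-3a,6-dimethyl-3a,4,7,8-tetrahydroazulene | CCOC(=C)C1=C2CCC(C)=CC[C@@]2(C)C=C1 | intermediate
14 | 1-[(3aS)-3a,6-dimethyl-3a,4,7,8-tetrahydroazulen-1-yl]ethan-1-one | CC(=O)C1=C2CCC(C)=CC[C@@]2(C)C=C1 | intermediate
15 | 1-[(3aS,5S,6R)-5,6-epoxy-3a,6-dimethyl-3a,4,5,6,7,8-hexahydroazulen-1-yl]ethan-1-one, oxirane oxygen anti to the 3a-methyl | C[C@@]12CCC3=C(C(C)=O)C=C[C@]3(C)C[C@@H]1O2 | intermediate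
16 | 1-[(1S,3aR,5S,6R,8aS)-5,6-epoxy-3a,6-dimethyldecahydroazulen-1-yl]ethan-1-one, H-1 and H-8a cis to each other and trans to the 3a-methyl | C[C@@]12CC[C@H]3[C@@H](C(C)=O)CC[C@]3(C)C[C@@H]1O2 | intermediate
17 | (2S)-2-[(1S,3aR,5S,6R,8aS)-5,6-epoxy-3a,6-dimethyldecahydroazulen-1-yl]pent-4-en-2-ol | C[C@@]12CC[C@H]3[C@@H]([C@@](C)(O)CC=C)CC[C@]3(C)C[C@@H]1O2 | intermediate
18 | (1S,3aR,5S,8aS)-1-[(2S)-2-hydroxypent-4-en-2-yl]-3a-methyl-6-methylidenedecahydroazulen-5-ol | C=C1CC[C@H]2[C@@H]([C@@](C)(O)CC=C)CC[C@]2(C)C[C@@H]1O | intermediate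
19 | (1S,3aR,5S,8aS)-1-[(2S)-2-hydroxypent-4-en-2-yl]-3a-methyl-6-methylidenedecahydroazulen-5-yl acetate | C=C1CC[C@H]2[C@@H]([C@@](C)(O)CC=C)CC[C@]2(C)C[C@@H]1OC(C)=O | intermediate
20 | (1S,3aR,5S,8aS)-1-[(2S,4E)-2,6-dihydroxy-6-methylhept-4-en-2-yl]-3a-methyl-6-methylidenedecahydroazulen-5-yl acetate | C=C1CC[C@H]2[C@@H]([C@@](C)(O)C/C=C/C(C)(C)O)CC[C@]2(C)C[C@@H]1OC(C)=O | target

Total step count: 14. Longest linear sequence: 13 steps (3 to 20, steps 2–14); the one-step branch 1 to 2 joins at step 4.

Steps most likely to fail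

Step 4 (key step). The hindered internal alkyne may insert slowly and with poor regiocontrol, which would put part of the ring alkene at C6=C7, and 2 may isomerise in competition. The fallback hands the regiochemistry to a silyl group on the alkyne and sets out from 2. The same rhodium catalysis with commercial trimethyl(prop-1-yn-1-yl)silane should give (2,5-dimethylcyclohepta-1,4-dien-1-yl)trimethylsilane F1, because silyl groups reliably take the alkyne carbon bound to rhodium. Ipso-iododesilylation with N-iodosuccinimide in hexafluoroisopropanol at 0 °C should then give 1-iodo-2,5-dimethylcyclohepta-1,4-diene F2. A carbonylative Stille coupling (CO, Pd(PPh3)4, commercial (E)-tributyl[2-(trimethylsilyl)ethenyl]stannane) comes back to the route at 9, and steps 2, 3 and 5 are then not needed.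

Step 6. The torquoselectivity may be insufficient, or the catalyst may not turn over, because the electrocyclisation has to create a quaternary centre. The fallback moves the enantio-determining event to a reagent-controlled epoxidation and sets out from 9. FeCl3 (1.1 equiv) in CH2Cl2 at −30 °C should give racemic 3a,6-dimethyl-4,7,8,8a-tetrahydroazulen-1(3aH)-one F3. Steps 7 and 8 are run unchanged on the racemate, through racemic lithium dienolate F4 (not isolated), racemic triflate F5 and racemic ethoxy triene F6 (not isolated), to racemic dienone F7. In place of step 9 a Shi epoxidation is used (fructose-derived chiral ketone of the enantiomeric series that gives the (5S,6R)-oxirane, KHSO5, K2CO3, MeCN–dimethoxymethane–water, 0 °C). The (3aS) half of F7 is the matched case and should give 15. The (3aR) half should react more slowly and give the diastereomeric epoxide F8, which is removed by chromatography together with unreacted material. The route is rejoined at 15.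

Step 10. Hydrogen may be delivered to the wrong face of the tetrasubstituted enone, the reduction may stall at the partly reduced stage, or the oxirane may be hydrogenolysed. The fallback separates the two reductions, epoxidises afterwards, and sets out from 14. RhCl(PPh3)3 and H2 in benzene should saturate only the disubstituted C2=C3 alkene and give 1-[(3aR)-3a,6-dimethyl-2,3,3a,4,7,8-hexahydroazulen-1-yl]ethan-1-one F9. Li in NH3/THF with t-BuOH (1 equiv) at −78 °C, then NH4Cl, should reduce the enone by electron transfer; the C8a carbanion should take the trans-fused configuration and the enolate should be protonated at C1 from the open face, giving 1-[(1S,3aR,8aS)-3a,6-dimethyl-1,2,3,3a,4,7,8,8a-octahydroazulen-1-yl]ethan-1-one F10. mCPBA should then epoxidise the C5=C6 alkene of the trans-fused skeleton anti to the angular methyl, and the route is rejoined at 16.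

Further compounds
F1 | step 4 | (2,5-dimethylcyclohepta-1,4-dien-1-yl)trimethylsilane | C[Si](C)(C)C1=C(C)CC=C(C)CC1
F2 | step 4 | 1-iodo-2,5-dimethylcyclohepta-1,4-diene | IC1=C(C)CC=C(C)CC1
F3 | step 6 | racemic 3a,6-dimethyl-4,7,8,8a-tetrahydroazulen-1(3aH)-one | CC1=CCC2(C)C=CC(=O)C2CC1
F4 | step 6 | racemic lithium 3a,6-dimethyl-3a,4,7,8-tetrahydroazulen-1-olate | CC1=CCC2(C)C=CC(O[Li])=C2CC1
F5 | step 6 | racemic 3a,6-dimethyl-3a,4,7,8-tetrahydroazulen-1-yl trifluoromethanesulfonate | CC1=CCC2(C)C=CC(OS(=O)(=O)C(F)(F)F)=C2CC1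
F6 | step 6 | racemic 1-(1-ethoxyethenyl)-3a,6-dimethyl-3a,4,7,8-tetrahydroazulene | CCOC(=C)C1=C2CCC(C)=CCC2(C)C=C1
F7 | step 6 | racemic 1-(3a,6-dimethyl-3a,4,7,8-tetrahydroazulen-1-yl)ethan-1-one | CC(=O)C1=C2CCC(C)=CCC2(C)C=C1
F8 | step 6 | 1-[(3aR,5S,6R)-5,6-epoxy-3a,6-dimethyl-3a,4,5,6,7,8-hexahydroazulen-1-yl]ethan-1-one | C[C@@]12CCC3=C(C(C)=O)C=C[C@@]3(C)C[C@@H]1O2
F9 | step 10 | 1-[(3aR)-3a,6-dimethyl-2,3,3a,4,7,8-hexahydroazulen-1-yl]ethan-1-one | CC(=O)C1=C2CCC(C)=CC[C@@]2(C)CC1
F10 | step 10 | 1-[(1S,3aR,8aS)-3a,6-dimethyl-1,2,3,3a,4,7,8,8a-octahydroazulen-1-yl]ethan-1-one | CC1=CC[C@@]2(C)CC[C@H](C(C)=O)[C@@H]2CC1
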